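**Plan**
1. Retrosynthetic cuts, in order: the catechol ketal; the furan ring at C3–C1' (C–H arylation) and at C2–O (addition–elimination); ring D (the pyran) at its C(CH3)2–CH= bond; the C3–I and C2–S handles; ring C back to an acetophenone plus CS2; the ring B prenyl C–C bond.
2. Forward order: ring A is built with its substitution fixed by symmetry, ring C is closed by CS2 annulation, ring D is closed on the chromone (key step), the ring B phenol is attached through oxygen at C2, the furan ring is closed, and the ketal is removed.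
3. Enabling feature: ring D is a 2,2-dimethyl-2H-pyran fused at C7–O/C8 of ring A. Its O–C(CH3)2 carbon is the methine of an isopropyl ether in disguise, and that tertiary C–H lies 1,5 to the inner carbon of an ethynyl group on C8. A hydride shift followed by C–C closure therefore converts "isopropyl ether + alkyne" into the pyran with no change of oxidation level.
4. Regiochemistry: 4-methyl-3,5-di(propan-2-yloxy)phenol has a mirror plane, so its one free OH (para to the methyl) becomes O1 and the methyl ends at C6. The C8 alkyne is flanked only by O1 and the C7 isopropyl ether, and ring B has one free position ortho to its ether oxygen.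
5. Stereochemistry: the target has no stereocentre; the ring D alkene is cis by ring constraint and the prenyl alkene carries two identical methyls, so nothing has to be set.

Key step: step 10

Remark: positions are numbered as in an isoflavone (ring C: O1, C2, C3, C4; ring A: C4a to C8a; ring B: C1' to C6'; the pyran is ring D); all starting materials and reagents named are taken to be commercial.

Step 1
Reactants: 1 2-methylbenzene-1,3-diol (2-methylresorcinol)
Product: 2 2-methyl-1,3-di(propan-2-yloxy)benzene
Conditions: 2-bromopropane (3 equiv), K2CO3, DMF, 70 °C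
Reagents that add atoms: 2-bromopropane CC(C)Br
Why: Williamson ether synthesis on both phenols, with excess secondary bromide to offset E2 loss; one of these isopropyl groups later supplies the C(CH3)2 carbon of ring D.

Step 2
Reactants: 2 2-methyl-1,3-di(propan-2-yloxy)benzene
Product: 4 4-methyl-3,5-di(propan-2-yloxy)phenol, via pinacol boronate 3 (not isolated)
Conditions: B2pin2 (1.0 equiv), [Ir(OMe)(cod)]2 (1.5 mol %), 4,4'-di-tert-butyl-2,2'-bipyridine (3 mol %), THF, 80 °C; then aq. NaOH, H2O2, 0 °C to rt
Reagents that add atoms: bis(pinacolato)diboron CC1(C)OB(OC1(C)C)B1OC(C)(C)C(C)(C)O1 (boryl group of 3); hydrogen peroxide OO (phenol oxygen of 4)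
Why: Sterically governed iridium-catalysed C–H borylation should take the only ring C–H without an ortho substituent (para to the methyl), and alkaline peroxide oxidation of the C–B bond then gives the symmetric phenol.

Step 3
Reactants: 4 4-methyl-3,5-di(propan-2-yloxy)phenol
Product: 5 1-[6-hydroxy-3-methyl-2,4-di(propan-2-yloxy)phenyl]ethan-1-one
Conditions: Ac2O (1.2 equiv), BF3·OEt2 (2 equiv), CH2Cl2, 0 °C to rt; aq. NaHCO3
Reagents that add atoms: acetic anhydride CC(=O)OC(C)=O
Why: Friedel–Crafts (Fries-type) ortho-acetylation of a phloroglucinol-like arene whose two open positions are equivalent, so one ketone should form whose only free ortho OH is the one para to the methyl.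

Step 4
Reactants: 5 1-[6-hydroxy-3-methyl-2,4-di(propan-2-yloxy)phenyl]ethan-1-one
Product: 6 1-[2-hydroxy-3-iodo-5-methyl-4,6-di(propan-2-yloxy)phenyl]ethan-1-one
Conditions: NIS (1.05 equiv), MeCN, 0 °C to rt
Reagents that add atoms: N-iodosuccinimide O=C1CCC(=O)N1I
Why: Electrophilic aromatic iodination at the only remaining ring C–H, which is activated by the ortho hydroxyl and the ortho and para alkoxy groups.

Step 5
Reactants: 6 1-[2-hydroxy-3-iodo-5-methyl-4,6-di(propan-2-yloxy)phenyl]ethan-1-one
Product: 8 8-iodo-6-methyl-2-(methylsulfanyl)-5,7-di(propan-2-yloxy)-4H-chromen-4-one, via chromene-2-thione 7 (not isolated)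
Conditions: t-BuOK (3 equiv), CS2 (1.5 equiv), THF, 0 °C to rt; then MeI, rt
Reagents that add atoms: carbon disulfide S=C=S; iodomethane CI
Why: Known carbon disulfide annulation of 2-hydroxyacetophenones: the enolate adds to CS2, the single free phenoxide closes the pyran-2-thione with loss of hydrosulfide, and the soft thione sulfur is S-methylated to the 2-(methylsulfanyl)chromone.

Step 6
Reactants: 8 8-iodo-6-methyl-2-(methylsulfanyl)-5,7-di(propan-2-yloxy)-4H-chromen-4-one
Product: 9 5-hydroxy-8-iodo-6-methyl-2-(methylsulfanyl)-7-(propan-2-yloxy)-4H-chromen-4-one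
Conditions: BCl3 (1.2 equiv), CH2Cl2, −78 to −20 °C; aq. work-up
Reagents that add atoms: none
Why: Chelation-controlled Lewis-acid dealkylation, in which BCl3 bound to the C4 carbonyl should cleave only the peri (C5) isopropyl ether and leave the C7 isopropyl ether for the key step.

Step 7
Reactants: 9 5-hydroxy-8-iodo-6-methyl-2-(methylsulfanyl)-7-(propan-2-yloxy)-4H-chromen-4-one
Product: 11 8-ethynyl-5-hydroxy-6-methyl-2-(methylsulfanyl)-7-(propan-2-yloxy)-4H-chromen-4-one, via silyl alkyne 10 (not isolated)
Conditions: ethynyltrimethylsilane (2 equiv), PdCl2(PPh3)2 (5 mol %), CuI (10 mol %), Et3N, DMF, 60 °C; filtration; then K2CO3 (0.2 equiv), MeOH, rt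
Reagents that add atoms: ethynyltrimethylsilane C#C[Si](C)(C)C
Why: Sonogashira coupling at the only carbon–halogen bond followed by base-catalysed methanolysis of the C–Si bond; the alkyne has no free ortho hydroxyl (its neighbours are O1 and the isopropyl ether), so no furan can form.

Step 8
Reactants: 11 8-ethynyl-5-hydroxy-6-methyl-2-(methylsulfanyl)-7-(propan-2-yloxy)-4H-chromen-4-one
Product: 12 8-ethynyl-5-hydroxy-3-iodo-6-methyl-2-(methylsulfanyl)-7-(propan-2-yloxy)-4H-chromen-4-one
Conditions: NIS (1.1 equiv), MeCN, 0 °C, dark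
Reagents that add atoms: N-iodosuccinimide O=C1CCC(=O)N1I
Why: Electrophilic iodination at C3, the nucleophilic α-carbon of the push–pull (ketene O,S-acetal) enone; ring A has no free position and a terminal alkyne should not react with NIS without base or a silver salt.

Step 9
Reactants: 12 8-ethynyl-5-hydroxy-3-iodo-6-methyl-2-(methylsulfanyl)-7-(propan-2-yloxy)-4H-chromen-4-one
Product: 13 8-ethynyl-5-hydroxy-3-iodo-2-(methanesulfonyl)-6-methyl-7-(propan-2-yloxy)-4H-chromen-4-one
Conditions: mCPBA (2.5 equiv), CH2Cl2, 0 °C to rt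
Reagents that add atoms: 3-chloroperoxybenzoic acid OOC(=O)c1cccc(Cl)c1
Why: Peracid oxidation of the sulfide to the sulfone, which makes C2 an addition–elimination site; it is done here because no electron-rich alkene is yet present, and the alkyne, the C–I bond and the chelated phenol should be inert.

Step 10
Reactants: 13 8-ethynyl-5-hydroxy-3-iodo-2-(methanesulfonyl)-6-methyl-7-(propan-2-yloxy)-4H-chromen-4-one
Product: 14 5-hydroxy-3-iodo-2-(methanesulfonyl)-6,8,8-trimethyl-4H,8H-pyrano[2,3-f]chromen-4-one
Conditions: (XPhos)Au(NCMe)SbF6 (5 mol %), 4 Å MS, ClCH2CH2Cl, 70 °C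
Reagents that add atoms: none
Why: Proposed new method: the cationic gold catalyst binds the terminal alkyne and places positive charge on the aryl-bound inner carbon, which lies 1,5 to the tertiary C–H of the 7-O-isopropyl group; through-space 1,5-hydride transfer (six-membered transition state) gives an aryl oxocarbenium ion (ArO+=CMe2) and an alkenyl-gold species, whose gold-bearing terminal carbon attacks the oxocarbenium carbon with release of the catalyst, so that the bond formed is C(CH3)2–CH= and the alkyne becomes the C=C of the pyran in a redox-neutral isomerisation. The closest known reaction type is the π-acid-catalysed hydride-transfer cyclisation (intramolecular hydroalkylation) of alkynes tethered to alkyl ethers, together with the acid-catalysed 1,5-hydride shift and ring closure of ortho-alkoxybenzylidene malonates to chromans, which shows that an aryl ether with its oxygen inside the tether can be the donor; an aryl isopropyl ether paired with a plain ortho-ethynyl group has not been shown. Ring D is the only ring closed, by 6-endo-trig attack of the alkenyl carbon on the C=O+ carbon, with both unsaturated units ending inside the ring. No stereocentre is formed and the new alkene is cis by ring constraint. The step needs hydride transfer to win over 5-endo attack of the ether oxygen on the alkyne (which would end in loss of propene and a furan) and six- over five-membered C–C closure: only hydride can reach the electrophilic inner carbon (oxygen attack there would give a four-membered ring), the oxygen lone pair is partly drained by the para carbonyl and shielded by the C6 methyl, an α-oxy tertiary C–H is a good hydride donor, and closure through the terminal carbon keeps the developing charge benzylic and β to gold. Site selectivity is built in because the C8 alkyne has the ring oxygen O1 on its other side and the C5 ether has already been cleaved, and the sulfone, the C3 iodide and the chelated 5-OH are not ligands for monovalent gold.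

Step 11
Reactants: 15 benzene-1,2,4-triol
Product: 16 2,2-diphenyl-1,3-benzodioxol-5-ol
Conditions: Ph2CCl2 (1.1 equiv), diphenyl ether, 170 °C, N2 stream
Reagents that add atoms: dichlorodiphenylmethane ClC(Cl)(c1ccccc1)c1ccccc1
Why: Ketalisation of a catechol with a gem-dichloride; only the vicinal diol can form the five-membered dioxole, so the third hydroxyl should stay free.

Step 12
Reactants: 16 2,2-diphenyl-1,3-benzodioxol-5-ol
Product: 17 5-(methoxymethoxy)-2,2-diphenyl-1,3-benzodioxole
Conditions: MOMCl, i-Pr2NEt, CH2Cl2, 0 °C to rt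
Reagents that add atoms: chloromethyl methyl ether COCCl
Why: Standard MOM ether formation, which installs the ortho-directing group for the next step.

Step 13
Reactants: 17 5-(methoxymethoxy)-2,2-diphenyl-1,3-benzodioxole
Product: 19 5-(methoxymethoxy)-4-(3-methylbut-2-en-1-yl)-2,2-diphenyl-1,3-benzodioxole, via aryllithium 18 (not isolated)
Conditions: n-BuLi (1.2 equiv), THF, −78 to 0 °C; then CuBr·SMe2 (10 mol %), 1-bromo-3-methylbut-2-ene, −78 °C to rt
Reagents that add atoms: n-butyllithium [Li]CCCC (lithium of 18 only); 1-bromo-3-methylbut-2-ene CC(C)=CCBr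
Why: Directed ortho-metalation removes the proton flanked by the OMOM group and a dioxole oxygen (cooperative coordination and inductive acidification), and copper-catalysed allylic substitution of prenyl bromide by the aryllithium should give the linear prenyl arene.

Step 14
Reactants: 19 5-(methoxymethoxy)-4-(3-methylbut-2-en-1-yl)-2,2-diphenyl-1,3-benzodioxole
Product: 20 4-(3-methylbut-2-en-1-yl)-2,2-diphenyl-1,3-benzodioxol-5-ol
Conditions: conc. HCl (cat.), MeOH/THF, 40 °C
Reagents that add atoms: none
Why: Acid-catalysed acetal methanolysis of the MOM ether under conditions that should leave the more robust benzophenone ketal and the prenyl group untouched.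

Step 15
Reactants: 14 5-hydroxy-3-iodo-2-(methanesulfonyl)-6,8,8-trimethyl-4H,8H-pyrano[2,3-f]chromen-4-one; 20 4-(3-methylbut-2-en-1-yl)-2,2-diphenyl-1,3-benzodioxol-5-ol
Product: 21 5-hydroxy-3-iodo-6,8,8-trimethyl-2-{[4-(3-methylbut-2-en-1-yl)-2,2-diphenyl-1,3-benzodioxol-5-yl]oxy}-4H,8H-pyrano[2,3-f]chromen-4-one
Conditions: K2CO3 (1.5 equiv), DMF, 0 °C to rt
Reagents that add atoms: none
Why: Nucleophilic vinylic substitution (addition–elimination) at C2 of the 2-sulfonylchromone, in which the phenoxide adds to the doubly activated enone carbon and methanesulfinate leaves.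

Step 16
Reactants: 21 5-hydroxy-3-iodo-6,8,8-trimethyl-2-{[4-(3-methylbut-2-en-1-yl)-2,2-diphenyl-1,3-benzodioxol-5-yl]oxy}-4H,8H-pyrano[2,3-f]chromen-4-one
Product: 22 Triquetrumone A 4',5'-O-diphenylmethylene ketal
Conditions: Pd(OAc)2 (10 mol %), PCy3·HBF4 (20 mol %), K2CO3 (2 equiv), PivOH (30 mol %), DMA, 100 °C
Reagents that add atoms: none
Why: Intramolecular palladium-catalysed direct C–H arylation, in which zerovalent palladium inserts into the C3–I bond and carboxylate-assisted metalation of the only free position ortho to the ether oxygen closes the furan ring (the other ortho position carries the prenyl group).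

Step 17
Reactants: 22 Triquetrumone A 4',5'-O-diphenylmethylene ketal
Product: 23 Triquetrumone A
Conditions: AcOH/H2O (4:1), 80 °C
Reagents that add atoms: none
Why: Acid-catalysed hydrolysis of the benzophenone ketal in aqueous acetic acid, a medium expected to be too weak to cyclise the prenyl group onto the new ortho hydroxyl or to hydrate the chromene.

**Compound list**
1 | 2-methylbenzene-1,3-diol (2-methylresorcinol) | Cc1c(O)cccc1O | starting material
2 | 2-methyl-1,3-di(propan-2-yloxy)benzene | Cc1c(OC(C)C)cccc1OC(C)C | intermediate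
3 | 2-[4-methyl-3,5-di(propan-2-yloxy)phenyl]-4,4,5,5-tetramethyl-1,3,2-dioxaborolane | Cc1c(OC(C)C)cc(cc1OC(C)C)B1OC(C)(C)C(C)(C)O1 | intermediate
4 | 4-methyl-3,5-di(propan-2-yloxy)phenol | Cc1c(OC(C)C)cc(O)cc1OC(C)C | intermediate
5 | 1-[6-hydroxy-3-methyl-2,4-di(propan-2-yloxy)phenyl]ethan-1-one | CC(=O)c1c(O)cc(OC(C)C)c(C)c1OC(C)C | intermediate
6 | 1-[2-hydroxy-3-iodo-5-methyl-4,6-di(propan-2-yloxy)phenyl]ethan-1-one | CC(=O)c1c(O)c(I)c(OC(C)C)c(C)c1OC(C)C | intermediate
7 | 4-hydroxy-8-iodo-6-methyl-5,7-di(propan-2-yloxy)-2H-chromene-2-thione | Oc1cc(=S)oc2c(I)c(OC(C)C)c(C)c(OC(C)C)c12 | intermediate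
8 | 8-iodo-6-methyl-2-(methylsulfanyl)-5,7-di(propan-2-yloxy)-4H-chromen-4-one | CSc1cc(=O)c2c(OC(C)C)c(C)c(OC(C)C)c(I)c2o1 | intermediate
9 | 5-hydroxy-8-iodo-6-methyl-2-(methylsulfanyl)-7-(propan-2-yloxy)-4H-chromen-4-one | CSc1cc(=O)c2c(O)c(C)c(OC(C)C)c(I)c2o1 | intermediate
10 | 5-hydroxy-6-methyl-2-(methylsulfanyl)-7-(propan-2-yloxy)-8-[(trimethylsilyl)ethynyl]-4H-chromen-4-one | CSc1cc(=O)c2c(O)c(C)c(OC(C)C)c(C#C[Si](C)(C)C)c2o1 | intermediate
11 | 8-ethynyl-5-hydroxy-6-methyl-2-(methylsulfanyl)-7-(propan-2-yloxy)-4H-chromen-4-one | CSc1cc(=O)c2c(O)c(C)c(OC(C)C)c(C#C)c2o1 | intermediate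
12 | 8-ethynyl-5-hydroxy-3-iodo-6-methyl-2-(methylsulfanyl)-7-(propan-2-yloxy)-4H-chromen-4-one | CSc1oc2c(C#C)c(OC(C)C)c(C)c(O)c2c(=O)c1I | intermediate
13 | 8-ethynyl-5-hydroxy-3-iodo-2-(methanesulfonyl)-6-methyl-7-(propan-2-yloxy)-4H-chromen-4-one | CS(=O)(=O)c1oc2c(C#C)c(OC(C)C)c(C)c(O)c2c(=O)c1I | intermediate
14 | 5-hydroxy-3-iodo-2-(methanesulfonyl)-6,8,8-trimethyl-4H,8H-pyrano[2,3-f]chromen-4-one | CS(=O)(=O)c1oc2c3C=CC(C)(C)Oc3c(C)c(O)c2c(=O)c1I | intermediate
15 | benzene-1,2,4-triol | Oc1ccc(O)c(O)c1 | starting material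
16 | 2,2-diphenyl-1,3-benzodioxol-5-ol | Oc1ccc2OC(c3ccccc3)(c3ccccc3)Oc2c1 | intermediate
17 | 5-(methoxymethoxy)-2,2-diphenyl-1,3-benzodioxole | COCOc1ccc2OC(c3ccccc3)(c3ccccc3)Oc2c1 | intermediate
18 | [5-(methoxymethoxy)-2,2-diphenyl-1,3-benzodioxol-4-yl]lithium | COCOc1ccc2OC(c3ccccc3)(c3ccccc3)Oc2c1[Li] | intermediate
19 | 5-(methoxymethoxy)-4-(3-methylbut-2-en-1-yl)-2,2-diphenyl-1,3-benzodioxole | COCOc1ccc2OC(c3ccccc3)(c3ccccc3)Oc2c1CC=C(C)C | intermediate
20 | 4-(3-methylbut-2-en-1-yl)-2,2-diphenyl-1,3-benzodioxol-5-ol | CC(C)=CCc1c(O)ccc2OC(c3ccccc3)(c3ccccc3)Oc12 | intermediate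
21 | 5-hydroxy-3-iodo-6,8,8-trimethyl-2-{[4-(3-methylbut-2-en-1-yl)-2,2-diphenyl-1,3-benzodioxol-5-yl]oxy}-4H,8H-pyrano[2,3-f]chromen-4-one | CC(C)=CCc1c(Oc2oc3c4C=CC(C)(C)Oc4c(C)c(O)c3c(=O)c2I)ccc2OC(c3ccccc3)(c3ccccc3)Oc12 | intermediate
22 | Triquetrumone A 4',5'-O-diphenylmethylene ketal (the target with its two catechol oxygens joined through a CPh2 carbon) | CC(C)=CCc1c2OC(c3ccccc3)(c3ccccc3)Oc2cc2c1oc1oc3c4C=CC(C)(C)Oc4c(C)c(O)c3c(=O)c12 | intermediate
23 | Triquetrumone A (5-hydroxy-6-methyl coumaronochromone with a 2,2-dimethylpyran fused at C7–O/C8, a 3'-prenyl group and 4',5'-hydroxyls; achiral) | CC(C)=CCc1c(O)c(O)cc2c1oc1oc3c4c(c(C)c(O)c3c(=O)c12)OC(C)(C)C=C4 | target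

**Step count**
Total: 17 steps. Longest linear sequence: 13 steps (steps 1 to 10, then 15 to 17); the ring B fragment takes steps 11 to 14.

**Steps most likely to fail**

Step 10 (the new method). Hydride transfer may lose to attack of the ether oxygen on the activated alkyne with loss of the isopropyl group, to closure through the inner carbon to a five-membered exo-methylene ring, or to hydration of the alkyne. The fallback gives up the C–H hydride shift and builds ring D by the classical Heck coupling and allylic cyclisation, which forms the other two bonds of the pyran. It sets out from 9 and comes back at 22.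
- Excess BCl3 (CH2Cl2, 0 °C to rt) removes the remaining isopropyl group of 9 to give 5,7-dihydroxy-8-iodo-6-methyl-2-(methylsulfanyl)-4H-chromen-4-one F1.
- Heck coupling with 2-methylbut-3-en-2-ol (Pd(OAc)2, Et3N, DMF, 90 °C) gives 5,7-dihydroxy-8-[(1E)-3-hydroxy-3-methylbut-1-en-1-yl]-6-methyl-2-(methylsulfanyl)-4H-chromen-4-one F2.
- Catalytic acid (PPTS, toluene, 60 °C) closes the 7-OH onto the allylic cation to give 5-hydroxy-6,8,8-trimethyl-2-(methylsulfanyl)-4H,8H-pyrano[2,3-f]chromen-4-one F3; C6 is blocked by methyl, so only the angular pyran can form.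
- H2O2 with catalytic Na2WO4 (MeOH, rt) oxidises the sulfide chemoselectively to 5-hydroxy-2-(methanesulfonyl)-6,8,8-trimethyl-4H,8H-pyrano[2,3-f]chromen-4-one F4.
- Addition–elimination with 20 (K2CO3, DMF) gives 5-hydroxy-6,8,8-trimethyl-2-{[4-(3-methylbut-2-en-1-yl)-2,2-diphenyl-1,3-benzodioxol-5-yl]oxy}-4H,8H-pyrano[2,3-f]chromen-4-one F5.
- Because electrophilic C3 iodination is not compatible with the chromene, the furan ring is closed by dehydrogenative C–H/C–H coupling with divalent palladium (Pd(OAc)2, AgOAc, PivOH, 110 °C), which gives 22.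

Step 16. Reductive loss of iodine or Heck-type insertion into the chromene or prenyl alkene may outrun C–H metalation at the hindered, electron-rich ring B. The fallback replaces the palladium cycle by a homolytic ring closure and runs from 21 to 22: irradiation at about 350 nm in degassed MeCN over K2CO3 cleaves the C3–I bond, the C3 radical adds to the free ortho position of the aryl ether, and loss of HI re-aromatises to 22. No compound outside the list arises (none F0).

Step 3. Chelation-assisted Lewis-acid cleavage of the isopropyl ether ortho to the new acetyl group would give a 2,6-dihydroxyacetophenone and erase the regiocontrol of the ring C closure. The fallback replaces electrophilic acylation by anionic acylation and runs from 4 to 5.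
- MOMCl and NaH convert 4 into 1-(methoxymethoxy)-4-methyl-3,5-di(propan-2-yloxy)benzene F6.
- n-BuLi (THF, 0 °C) lithiates one of the two equivalent positions between OMOM and O-isopropyl to give [2-(methoxymethoxy)-5-methyl-4,6-di(propan-2-yloxy)phenyl]lithium F7.
- N-methoxy-N-methylacetamide converts F7 into 1-[6-(methoxymethoxy)-3-methyl-2,4-di(propan-2-yloxy)phenyl]ethan-1-one F8.
- Catalytic HCl in MeOH removes the MOM group to give 5.

Further compounds
F1 | step 10 | 5,7-dihydroxy-8-iodo-6-methyl-2-(methylsulfanyl)-4H-chromen-4-one | CSc1cc(=O)c2c(O)c(C)c(O)c(I)c2o1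
F2 | step 10 | 5,7-dihydroxy-8-[(1E)-3-hydroxy-3-methylbut-1-en-1-yl]-6-methyl-2-(methylsulfanyl)-4H-chromen-4-one | CSc1cc(=O)c2c(O)c(C)c(O)c(/C=C/C(C)(C)O)c2o1
F3 | step 10 | 5-hydroxy-6,8,8-trimethyl-2-(methylsulfanyl)-4H,8H-pyrano[2,3-f]chromen-4-one | CSc1cc(=O)c2c(O)c(C)c3OC(C)(C)C=Cc3c2o1
F4 | step 10 | 5-hydroxy-2-(methanesulfonyl)-6,8,8-trimethyl-4H,8H-pyrano[2,3-f]chromen-4-one | CS(=O)(=O)c1cc(=O)c2c(O)c(C)c3OC(C)(C)C=Cc3c2o1
F5 | step 10 | 5-hydroxy-6,8,8-trimethyl-2-{[4-(3-methylbut-2-en-1-yl)-2,2-diphenyl-1,3-benzodioxol-5-yl]oxy}-4H,8H-pyrano[2,3-f]chromen-4-one | CC(C)=CCc1c(Oc2cc(=O)c3c(O)c(C)c4OC(C)(C)C=Cc4c3o2)ccc2OC(c3ccccc3)(c3ccccc3)Oc12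
F0 | step 16 | none | none
F6 | step 3 | 1-(methoxymethoxy)-4-methyl-3,5-di(propan-2-yloxy)benzene | COCOc1cc(OC(C)C)c(C)c(OC(C)C)c1
F7 | step 3 | [2-(methoxymethoxy)-5-methyl-4,6-di(propan-2-yloxy)phenyl]lithium | [Li]c1c(OCOC)cc(OC(C)C)c(C)c1OC(C)C
F8 | step 3 | 1-[6-(methoxymethoxy)-3-methyl-2,4-di(propan-2-yloxy)phenyl]ethan-1-one | CC(=O)c1c(OCOC)cc(OC(C)C)c(C)c1OC(C)C
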